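**Strategy.** The route rests on closing the cyclohexenone between C-5 (the carbinol carbon) and C-6 (the oxirane CH) of the 7-oxabicyclo[4.1.0]hept-3-en-2-one core. The step exploits two features: C-5 is the γ-carbon of the C-2/C-3/C-4 enone, and C-6/C-1 form the oxirane next to the C-2 ketone. An acyclic enone whose two γ-CH2O groups sit in an acetonide, and whose other ketone substituent is a quaternary α-chloro aldehyde, is deprotonated once. The vinylogous aldol addition forms C-5–C-6 and the resulting alkoxide displaces the chloride, so carbocycle and oxirane close in one operation and C-1, C-5 and C-6 are all set from the single chloride stereocentre.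

Key step: step 5

Remark (numbering): core atoms are numbered throughout as in 7-oxabicyclo[4.1.0]hept-3-ene: C-1 quaternary oxirane carbon, C-2 ketone, C-3, C-4, C-5 carbinol carbon, C-6 oxirane CH.
Assumption: the sense of induction of the copper bisoxazoline chlorination in step 4 is not secure for an α-formyl ketone, so the ligand antipode that delivers (S)-10 is the one to be used; compound 2 is taken as a purchasable building block.

Step 1
Reactants: 1 dimethyl (2-oxopropyl)phosphonate; 2 methyl (2E)-4-bromo-2-methylbut-2-enoate
Product: 4 methyl (2E)-7-(dimethoxyphosphoryl)-2-methyl-6-oxohept-2-enoate, via phosphonate dianion 3 (not isolated)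
Conditions: NaH, THF, 0 °C; n-BuLi, 0 °C; then 2, −78 → 0 °C; AcOH quench
Reagents that add atoms: none
Why: Dianion alkylation of a β-ketophosphonate, in which the more basic terminal carbanion of 3 should be alkylated by the primary allylic bromide in an SN2 reaction faster than it adds to the α-methyl-substituted enoate, leaving the (E)-alkene untouched and forming no stereocentre.

Step 2
Reactants: 4 methyl (2E)-7-(dimethoxyphosphoryl)-2-methyl-6-oxohept-2-enoate; 5 2,2-dimethyl-1,3-dioxan-5-one
Product: 7 methyl (2E)-7-(2,2-dimethyl-1,3-dioxan-5-ylidene)-2-methyl-6-oxohept-2-enoate, via sodium phosphonate 6 (not isolated)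
Conditions: NaH, THF, 0 °C; then 5, 0 °C → rt
Reagents that add atoms: none
Why: Horner–Wadsworth–Emmons olefination of the activated α,α′-dialkoxy ketone 5 by the stabilised phosphonate anion 6, where the new alkene is exocyclic to a symmetrical dioxane so that neither alkene isomers nor a stereocentre arise.

Step 3
Reactants: 7 methyl (2E)-7-(2,2-dimethyl-1,3-dioxan-5-ylidene)-2-methyl-6-oxohept-2-enoate
Product: 9 methyl (2E)-7-(2,2-dimethyl-1,3-dioxan-5-ylidene)-5-formyl-2-methyl-6-oxohept-2-enoate (held mainly as its hydroxymethylene enol), via lithium enolate 8 (not isolated)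
Conditions: LiN(SiMe3)2 (1.1 equiv), THF, −78 °C; HCO2CH2CF3, −78 °C; AcOH quench
Reagents that add atoms: 2,2,2-trifluoroethyl formate, O=COCC(F)(F)F
Why: Kinetic deprotonation of the enone at its α′-CH2 should give the cross-conjugated enolate 8, and Claisen-type C-formylation with the reactive trifluoroethyl formate then gives the α-formyl ketone, whose chain C-5 stays configurationally labile at this stage.

Step 4
Reactants: 9 methyl (2E)-7-(2,2-dimethyl-1,3-dioxan-5-ylidene)-5-formyl-2-methyl-6-oxohept-2-enoate
Product: 10 methyl (2E,5S)-5-chloro-7-(2,2-dimethyl-1,3-dioxan-5-ylidene)-5-formyl-2-methyl-6-oxohept-2-enoate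
Conditions: NCS (1.05 equiv), Cu(OTf)2 (10 mol %), tBu-box ligand (11 mol %), Et2O, 0 °C; short silica plug, used directly
Reagents that add atoms: N-chlorosuccinimide, ClN1C(=O)CCC1=O
Why: Catalytic enantioselective electrophilic α-chlorination of a 2-substituted 1,3-dicarbonyl compound, in which the divalent copper bisoxazoline complex binds the enolised keto aldehyde as a bidentate chelate and leaves one enolate face open to NCS, setting the quaternary C–Cl centre that later becomes C-1.

Step 5
Reactants: 10 methyl (2E,5S)-5-chloro-7-(2,2-dimethyl-1,3-dioxan-5-ylidene)-5-formyl-2-methyl-6-oxohept-2-enoate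
Product: 13 methyl (2E)-4-[(1R,5R,6R)-5-hydroxy-4-(hydroxymethyl)-2-oxo-7-oxabicyclo[4.1.0]hept-3-en-1-yl]-2-methylbut-2-enoate 4-CH2O/5-O isopropylidene acetal, via potassium dienolate 11 (not isolated), via chlorohydrin alkoxide 12 (not isolated)
Conditions: KN(SiMe3)2 (1.0 equiv), THF (0.01 M), −78 → −20 °C
Reagents that add atoms: none
Why: KN(SiMe3)2 removes a γ-proton from an OCH2 of the dioxane to give dienolate 11, whose γ-carbon adds to the tethered non-enolisable aldehyde, and alkoxide 12 then displaces the tertiary α-keto chloride. The closest known reaction types are the intramolecular vinylogous aldol addition and the halohydrin-alkoxide ring closure that ends a Darzens condensation or follows aldol additions to α-chloro aldehydes. The carbocycle closes in a 6-(enolendo)-exo-trig mode (attack through the α-carbon would need a four-membered ring) and the oxirane in a 3-exo-tet mode. C-1 is inverted by the SN2 closure, so the chloride configuration of 10 fixes the oxirane face; C-6 follows because only the alkoxide anti-periplanar to C–Cl can close while the aldol step is reversible; C-5 should end with its acetal oxygen cis to the oxirane because the alternative closing transition state holds that oxygen 1,3-diaxial to the departing chloride. The step needs γ-deprotonation of 10 in preference to that of product 13, whose dienolate would open the oxirane: the quaternary chloro carbon leaves the four γ-CH2O hydrogens of 10 as its only acidic C–H and blocks dehydration to an aromatisable dienone, whereas 13 has a single hindered γ-hydrogen and meets no excess base. The reactive dienolate geometry (C-1 carbon cis to C-4) should be reached by equilibration of the potassium dienolate on warming.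

Step 6
Reactants: 13 acetonide-protected epoxy enone methyl ester (C-3 unsubstituted)
Product: 14 3-iodo derivative of 13 (iodine on C-3; 1R,5R,6R)
Conditions: I2 (2 equiv), pyridine/CH2Cl2 (1:1), 0 °C → rt, dark
Reagents that add atoms: iodine, II
Why: Amine-mediated α-iodination of a cyclic enone (conjugate addition of pyridine, iodination of the enolate, elimination), a reaction type that tolerates 3-substituted cyclohexenones and oxiranes, while pyridine is too weak a base to deprotonate C-5 and no stereocentre is touched.

Step 7
Reactants: 14 3-iodo derivative of 13; 15 (1E)-hept-1-en-1-ylboronic acid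
Product: 16 methyl ester and 4-CH2O/5-O acetonide of the target (3-[(1E)-hept-1-en-1-yl] derivative of 13)
Conditions: Pd2(dba)3 (5 mol %), AsPh3 (20 mol %), Ag2O, THF/H2O (8:1), rt
Reagents that add atoms: none
Why: Suzuki–Miyaura coupling of the α-iodo enone with the (E)-alkenylboronic acid should proceed with retention of alkene geometry, with Ag2O as a mild non-basic promoter that spares the γ-hydrogen at C-5 and the oxirane.

Step 8
Reactants: 16 methyl ester and acetonide of the target
Product: 18 4-CH2O/5-O acetonide of the target acid, via trimethylstannyl ester 17 (not isolated)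
Conditions: Me3SnOH (5 equiv), 1,2-dichloroethane, 70 °C; 1 M HCl work-up
Reagents that add atoms: trimethyltin hydroxide, C[Sn](C)(C)O
Why: Me3SnOH cleaves the methyl ester under nearly neutral conditions by acyl–oxygen cleavage to stannyl ester 17, avoiding hydroxide that could deprotonate C-5 and open the oxirane, and the acidic work-up frees the acid without affecting any stereocentre.

Step 9
Reactants: 18 4-CH2O/5-O acetonide of the target acid
Product: 19 (2E)-4-[(1R,5R,6R)-3-[(1E)-hept-1-en-1-yl]-5-hydroxy-4-(hydroxymethyl)-2-oxo-7-oxabicyclo[4.1.0]hept-3-en-1-yl]-2-methylbut-2-enoic acid (CNP0332048.1)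
Conditions: AcOH/H2O (4:1), 40 °C
Reagents that add atoms: none
Why: Mild aqueous acid should hydrolyse the six-membered isopropylidene acetal to the primary and secondary alcohols, while the oxirane is deactivated toward acid opening by the adjacent ketone and no stereocentre is changed.

**Compound list**

1 | dimethyl (2-oxopropyl)phosphonate | CC(=O)CP(=O)(OC)OC | starting material
2 | methyl (2E)-4-bromo-2-methylbut-2-enoate | BrC/C=C(\C)C(=O)OC | starting material
3 | sodium lithium dianion of 1 (carbanions at CH3 and at PCH2) | [Na+].[Li+].[CH2-]C(=O)[CH-]P(=O)(OC)OC | intermediate (not isolated)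
4 | methyl (2E)-7-(dimethoxyphosphoryl)-2-methyl-6-oxohept-2-enoate | COP(=O)(OC)CC(=O)CC/C=C(\C)C(=O)OC | intermediate
5 | 2,2-dimethyl-1,3-dioxan-5-one | CC1(C)OCC(=O)CO1 | starting material
6 | sodium salt of 4 (carbanion at PCH) | [Na+].COP(=O)(OC)[CH-]C(=O)CC/C=C(\C)C(=O)OC | intermediate (not isolated)
7 | methyl (2E)-7-(2,2-dimethyl-1,3-dioxan-5-ylidene)-2-methyl-6-oxohept-2-enoate | CC1(C)OCC(=CC(=O)CC/C=C(\C)C(=O)OC)CO1 | intermediate
8 | lithium enolate of 7 (cross-conjugated, C-5/C-6 of the chain) | [Li+].[O-]C(=CC/C=C(\C)C(=O)OC)C=C1COC(C)(C)OC1 | intermediate (not isolated)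
9 | methyl (2E)-7-(2,2-dimethyl-1,3-dioxan-5-ylidene)-5-formyl-2-methyl-6-oxohept-2-enoate (drawn as keto aldehyde; C-5 labile) | O=CC(C/C=C(\C)C(=O)OC)C(=O)C=C1COC(C)(C)OC1 | intermediate
10 | methyl (2E,5S)-5-chloro-7-(2,2-dimethyl-1,3-dioxan-5-ylidene)-5-formyl-2-methyl-6-oxohept-2-enoate | Cl[C@](C=O)(C/C=C(\C)C(=O)OC)C(=O)C=C1COC(C)(C)OC1 | intermediate
11 | potassium dienolate of 10 (2,2-dimethyl-4H-1,3-dioxin-5-yl enolate) | [K+].Cl[C@](C=O)(C/C=C(\C)C(=O)OC)C([O-])=CC1=COC(C)(C)OC1 | intermediate (not isolated)
12 | potassium alkoxide of the cyclised chlorohydrin (O− on future C-6, cis to the acetal oxygen on C-5, trans to Cl on future C-1) | [K+].C1=C2COC(C)(C)O[C@H]2[C@@H]([O-])[C@@](Cl)(C/C=C(\C)C(=O)OC)C1=O | intermediate (not isolated)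
13 | methyl (2E)-4-[(1R,5R,6R)-5-hydroxy-4-(hydroxymethyl)-2-oxo-7-oxabicyclo[4.1.0]hept-3-en-1-yl]-2-methylbut-2-enoate, 4-CH2O/5-O isopropylidene acetal | C1=C2COC(C)(C)O[C@H]2[C@H]3O[C@@]3(C/C=C(\C)C(=O)OC)C1=O | intermediate
14 | 3-iodo derivative of 13 (1R,5R,6R) | IC1=C2COC(C)(C)O[C@H]2[C@H]3O[C@@]3(C/C=C(\C)C(=O)OC)C1=O | intermediate
15 | (1E)-hept-1-en-1-ylboronic acid | CCCCC/C=C/B(O)O | starting material
16 | methyl ester and 4-CH2O/5-O acetonide of the target (1R,5R,6R) | CCCCC/C=C/C1=C2COC(C)(C)O[C@H]2[C@H]3O[C@@]3(C/C=C(\C)C(=O)OC)C1=O | intermediate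
17 | trimethylstannyl ester of 18 | CCCCC/C=C/C1=C2COC(C)(C)O[C@H]2[C@H]3O[C@@]3(C/C=C(\C)C(=O)O[Sn](C)(C)C)C1=O | intermediate (not isolated)
18 | 4-CH2O/5-O acetonide of the target acid (1R,5R,6R) | CCCCC/C=C/C1=C2COC(C)(C)O[C@H]2[C@H]3O[C@@]3(C/C=C(\C)C(=O)O)C1=O | intermediate
19 | (2E)-4-[(1R,5R,6R)-3-[(1E)-hept-1-en-1-yl]-5-hydroxy-4-(hydroxymethyl)-2-oxo-7-oxabicyclo[4.1.0]hept-3-en-1-yl]-2-methylbut-2-enoic acid | CCCCC/C=C/C1=C(CO)[C@@H](O)[C@H]2O[C@@]2(C/C=C(\C)C(=O)O)C1=O | target

**Totals**

Total step count: 9. Longest linear sequence: 9 steps (one linear sequence from 1; compounds 2, 5 and 15 are purchased).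

**Steps most likely to fail**

1. Step 5. Three processes threaten it: deprotonation of the product at C-5 followed by β-elimination that opens the oxirane; addition of the amide base to the very electrophilic aldehyde with loss of the formyl group; and persistence of the unreactive dienolate geometry, which would open the way to Favorskii-type loss of chloride. The fallback separates the two bond formations and avoids strong base. It sets out from 10: reversible soft enolisation with MgBr2·OEt2 and Et3N in CH2Cl2 at 0 °C, in which the magnesium chelate of the 1,3-dicarbonyl unit acidifies only 10, should give after a mildly acidic work-up the vinylogous aldol product, the chlorohydrin F1. Treatment of F1 with K2CO3 in MeCN at 0 °C then closes the oxirane and comes back to the route at 13.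

2. Step 4. Facial discrimination in the copper chelate of an aldehyde-derived 1,3-dicarbonyl may be poor, and the formyl group may be lost to water or alcohols during handling. The fallback replaces catalysis by a covalently bound auxiliary. It sets out from 9: condensation with (2R,5R)-2,5-dimethylpyrrolidine (toluene, molecular sieves) should give the enaminone F2. NCS in CH2Cl2 at −78 °C should chlorinate the face left open by the C2-symmetric amine to give the α-chloro iminium salt F3. Cold aqueous citric acid hydrolyses F3, releases the auxiliary as its ammonium salt (so that it cannot deformylate the product) and comes back to the route at 10; the antipodal amine is used if the induction runs the other way.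

3. Step 1. Conjugate addition of the dianion to the enoate, followed by cyclopropane closure onto the bromide, may compete with direct SN2 alkylation. The fallback installs the enoate after the alkylation. It sets out from 1: its dianion 3 is alkylated with allyl bromide to dimethyl (2-oxohex-5-en-1-yl)phosphonate F4. Cross-metathesis of F4 with excess methyl methacrylate (second-generation Grubbs catalyst, CH2Cl2, 40 °C) should give the (E)-trisubstituted enoate and comes back to the route at 4.

Further compounds
F1 | step 5 | cyclised chlorohydrin (protonated form of 12: OH on future C-6 cis to the acetal oxygen on C-5 and trans to Cl on future C-1) | C1=C2COC(C)(C)O[C@H]2[C@@H](O)[C@@](Cl)(C/C=C(\C)C(=O)OC)C1=O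
F2 | step 4 | (E)-enaminone of 9 with (2R,5R)-2,5-dimethylpyrrolidine | C[C@@H]1CC[C@@H](C)N1/C=C(\C/C=C(\C)C(=O)OC)C(=O)C=C2COC(C)(C)OC2
F3 | step 4 | α-chloro iminium succinimidate from F2 (quaternary C–Cl configured as in 10) | C[C@@H]1CC[C@@H](C)[N+]1=C[C@@](Cl)(C/C=C(\C)C(=O)OC)C(=O)C=C2COC(C)(C)OC2.O=C1CCC(=O)[N-]1
F4 | step 1 | dimethyl (2-oxohex-5-en-1-yl)phosphonate | C=CCCC(=O)CP(=O)(OC)OC
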